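## Retrosynthetic overview

1. The target is read as (13E)-6β-acetoxy-7α-(3-methylbutanoyloxy)labda-8,13-dien-15-oic acid (trans-decalin, 5α-H, 10β-CH3). The C15 acid is traced to a silyl-protected allylic alcohol. The 6β-acetate comes from α-face hydride reduction of a 6-ketone, and the 7α-ester from β-face reduction of a 7-ketone, both starting from a 6α-hydroxy-8-en-7-one.
2. The 9-alkyl-8-en-7-one is traced to the bicyclic 7-en-9-one by 1,2-addition of a C11–C16 organocerium reagent and oxidative 1,3-transposition.
3. Ring A (C1–C5, C10) is opened at C3–C4: a C4 cation, generated from an isopropenyl group on C5, is captured by a (Z)-vinylsilane arm on C10 (C1–C2=C3–Si).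
4. The feature the plan rests on: ring B (C5–C10) is (R)-carvone, which supplies the C5 stereocentre, the C8 methyl on the C7=C8 alkene, the C9 carbonyl and C4 with one of its methyls. The quaternary C10 is made by two enolate alkylations, CH3 first, then the silylallyl arm anti to the isopropenyl group.
5. Ring order: ring B is carvone itself; ring A is closed second, in the key step; the side chain and the C6/C7 oxygens follow.

Key step: step 5

Remark: ring positions are labdane numbers (ring A = C1–C5 and C10; ring B = C5–C10). Reagents that only deliver a small group are named with SMILES on the "Reagents that add atoms" lines and carry no compound number.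

## Route

Step 1
Reactants: 1 3-(trimethylsilyl)prop-2-yn-1-ol
Product: 2 (Z)-3-(trimethylsilyl)prop-2-en-1-ol
Conditions: H2 (1 atm), Ni2B from Ni(OAc)2·4H2O/NaBH4, ethylenediamine, EtOH, rt
Reagents that add atoms: none
Why: Syn semihydrogenation of the silylalkyne over amine-poisoned nickel boride should stop at the alkene and give the (Z)-vinylsilane.

Step 2
Reactants: 2 (Z)-3-(trimethylsilyl)prop-2-en-1-ol
Product: 3 (Z)-(3-bromoprop-1-en-1-yl)trimethylsilane
Conditions: PBr3 (0.4 equiv), pyridine (cat.), Et2O, −10 → 0 °C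
Reagents that add atoms: phosphorus tribromide, BrP(Br)Br
Why: SN2 displacement of the phosphite ester of the primary allylic alcohol by bromide at low temperature should keep the Z geometry and avoid allylic transposition.

Step 3
Reactants: 4 (R)-carvone
Product: 6 (5R)-2,6-dimethyl-5-(prop-1-en-2-yl)cyclohex-2-en-1-one (6-methylcarvone; 6S trans epimer major), via lithium dienolate 5 (not isolated)
Conditions: LiN(iPr)2, THF, −78 °C; MeI, −78 → 0 °C
Reagents that add atoms: iodomethane, CI
Why: Kinetic α′-deprotonation gives the cross-conjugated dienolate, which is C-methylated (enolate alkylation); the new centre forms as an epimer mixture of no consequence because it is re-enolised in step 4.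

Step 4
Reactants: 6 6-methylcarvone; 3 (Z)-(3-bromoprop-1-en-1-yl)trimethylsilane
Product: 8 (5S,6S)-2,6-dimethyl-5-(prop-1-en-2-yl)-6-[(2Z)-3-(trimethylsilyl)prop-2-en-1-yl]cyclohex-2-en-1-one (silylallyl arm trans to isopropenyl), via lithium enolate 7 (not isolated)
Conditions: LiN(iPr)2, THF, −78 → 0 °C; DMPU, 3, −78 °C → rt
Reagents that add atoms: none
Why: Enolate alkylation in which the tetrasubstituted enolate formed from either epimer of 6 is planar at C10 and the allylic bromide approaches anti to the pseudoaxial isopropenyl group on C5, so the arm ends trans and the methyl cis to it, which sets C10.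

Step 5
Reactants: 8 silylallyl methyl carvone
Product: 9 (4aS,8aS)-2,5,5,8a-tetramethyl-4a,5,8,8a-tetrahydronaphthalen-1(4H)-one (trans-fused dienone; alkenes at C7–C8 and C2–C3, ketone at C9)
Conditions: CF3CO2H–CH2Cl2 (1:4), 0 °C → rt
Reagents that add atoms: none
Why: Trifluoroacetic acid protonates the isopropenyl alkene at its CH2 terminus to give the tertiary C4 cation, now carrying both C4 methyls; the silicon-bearing vinyl carbon C3 attacks it, and the resulting β-silyl cation at C2 loses the silyl group to trifluoroacetate, leaving the C2–C3 alkene. The closest known reaction type is the vinylsilane-terminated cation–olefin cyclisation, together with acid-initiated closures of the isopropenyl cation of 6,6-dialkylated carvones. Ring A is closed by the C3–C4 bond in a six-membered endocyclic (6-endo-trig) mode with respect to the vinylsilane. No stereocentre is formed, since C4 becomes gem-dimethyl and C3 stays sp2; the trans fusion is decided by the existing C5 and C10 centres, whose reacting arms are trans on ring B and can only bridge as a trans-decalin, and the Z vinylsilane lets the ring alkene form as the required cis alkene. The step needs site selectivity for C3 over C2 and chemoselective protonation: attack through C3 gives a cation β to silicon and a six-membered ring, whereas attack through C2 would give a cation α to silicon and a five-membered ring, and the electron-rich isopropenyl group should be protonated in preference to the enone and the vinylsilane. The quaternary C10 rules out the acid-induced aromatisation known for carvone, and the tertiary trifluoroacetate formed reversibly from the cation re-ionises under the conditions.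

Step 6
Reactants: 9 trans-fused dienone
Product: 10 (4aS,8aS)-2,5,5,8a-tetramethyl-4a,5,6,7,8,8a-hexahydronaphthalen-1(4H)-one
Conditions: H2 (1–3 atm), RhCl(PPh3)3 (5 mol %), benzene–EtOH, rt
Reagents that add atoms: none
Why: Homogeneous hydrogenation with RhCl(PPh3)3 should reduce the cis-disubstituted C2–C3 alkene and leave the trisubstituted, conjugated C7–C8 alkene untouched; no stereocentre is formed.

Step 7
Reactants: 11 but-3-yn-1-ol
Product: 12 (but-3-yn-1-yloxy)(tert-butyl)dimethylsilane
Conditions: t-BuMe2SiCl, imidazole, CH2Cl2, rt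
Reagents that add atoms: tert-butyldimethylsilyl chloride, CC(C)(C)[Si](C)(C)Cl
Why: Imidazole-promoted silylation of the primary alcohol masks the hydroxyl for the organoaluminium step.

Step 8
Reactants: 12 (but-3-yn-1-yloxy)(tert-butyl)dimethylsilane
Product: 15 (E)-5-(tert-butyldimethylsilyloxy)-3-methylpent-2-en-1-ol, via alkenylalane 13 (not isolated), via lithium aluminate 14 (not isolated)
Conditions: Me3Al, Cp2ZrCl2 (0.2 equiv), CH2Cl2, 0 °C → rt; volatiles removed; n-BuLi, THF–hexane, −78 °C; (CH2O)n, → rt; aqueous work-up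
Reagents that add atoms: trimethylaluminium, C[Al](C)C; paraformaldehyde (formaldehyde unit), C=O
Why: Zirconium-catalysed Negishi carboalumination adds CH3 and Al syn across the terminal alkyne with the methyl on the internal carbon, and the aluminate made with n-BuLi is hydroxymethylated with retention, which sets the E trisubstituted C13–C14 alkene.

Step 9
Reactants: 15 (E)-5-(tert-butyldimethylsilyloxy)-3-methylpent-2-en-1-ol
Product: 16 (E)-1-(tert-butyldiphenylsilyloxy)-5-(tert-butyldimethylsilyloxy)-3-methylpent-2-ene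
Conditions: t-BuPh2SiCl, imidazole, DMF, rt
Reagents that add atoms: tert-butyldiphenylsilyl chloride, CC(C)(C)[Si](Cl)(c1ccccc1)c1ccccc1
Why: Imidazole-promoted silylation of the primary allylic alcohol installs the acid-stable silyl ether that carries C15 to the end of the route.

Step 10
Reactants: 16 bis-silyl ether
Product: 17 (E)-5-(tert-butyldiphenylsilyloxy)-3-methylpent-3-en-1-ol
Conditions: camphorsulfonic acid (cat.), MeOH–CH2Cl2, 0 °C
Reagents that add atoms: none
Why: Acid-catalysed methanolysis should cleave the primary tert-butyldimethylsilyl ether far faster than the tert-butyldiphenylsilyl ether (selective desilylation by acid lability).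

Step 11
Reactants: 17 (E)-5-(tert-butyldiphenylsilyloxy)-3-methylpent-3-en-1-ol
Product: 18 (E)-tert-butyl[(5-iodo-3-methylpent-2-en-1-yl)oxy]diphenylsilane
Conditions: I2, PPh3, imidazole, CH2Cl2, 0 °C → rt
Reagents that add atoms: iodine, II
Why: Appel-type iodination converts the primary homoallylic alcohol into the iodide by SN2 displacement of the oxyphosphonium ion, away from the alkene.

Step 12
Reactants: 18 homoallylic iodide; 10 bicyclic enone
Product: 21 (13E)-15-(tert-butyldiphenylsilyloxy)-9-hydroxylabda-7,13-diene (9β-OH expected), via alkyllithium 19 (not isolated), via organocerium reagent 20 (not isolated)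
Conditions: t-BuLi (2.1 equiv), Et2O–pentane, −78 °C; CeCl3 (anhydrous), THF, −78 °C; 10, −78 → −40 °C; aq. NH4Cl
Reagents that add atoms: none
Why: Iodine–lithium exchange at −78 °C gives the primary alkyllithium, transmetallation to the weakly basic organocerium reagent suppresses enolisation, and 1,2-addition to the hindered C9 carbonyl should occur from the α face opposite the axial C10 methyl; the C9 configuration is erased in step 13.

Step 13
Reactants: 21 tertiary allylic alcohol
Product: 22 (13E)-15-(tert-butyldiphenylsilyloxy)labda-8,13-dien-7-one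
Conditions: [C5H5NH][CrO3Cl] (pyridinium chlorochromate), 4 Å molecular sieves, CH2Cl2, rt
Reagents that add atoms: pyridinium chlorochromate, [O-][Cr](=O)(=O)Cl.c1cc[nH+]cc1
Why: Babler–Dauben oxidative transposition, in which the chromate ester of the tertiary allylic alcohol shifts by a [3,3] path to C7 and is oxidised there to the tetrasubstituted 8-en-7-one.

Step 14
Reactants: 22 8-en-7-one
Product: 24 (13E)-15-(tert-butyldiphenylsilyloxy)-6α-hydroxylabda-8,13-dien-7-one, via lithium dienolate 23 (not isolated)
Conditions: LiN(iPr)2, THF, −78 °C; 2-(phenylsulfonyl)-3-phenyloxaziridine, −78 °C; aq. NH4Cl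
Reagents that add atoms: 2-(phenylsulfonyl)-3-phenyloxaziridine, O=S(=O)(c1ccccc1)N1OC1c1ccccc1
Why: Kinetic α′-deprotonation at C6 gives the cross-conjugated dienolate, which the N-sulfonyloxaziridine should hydroxylate on the α face away from the syn-axial C4β and C10 methyls (Davis enolate oxidation); this centre is later passed through the ketone, so its configuration is not critical.

Step 15
Reactants: 24 6α-hydroxy enone
Product: 25 (13E)-15-(tert-butyldiphenylsilyloxy)-6α-(triethylsilyloxy)labda-8,13-dien-7-one
Conditions: Et3SiOTf, 2,6-lutidine, CH2Cl2, −78 → 0 °C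
Reagents that add atoms: triethylsilyl trifluoromethanesulfonate, CC[Si](CC)(CC)OS(=O)(=O)C(F)(F)F
Why: Silylation with the reactive triflate and a hindered weak base protects the hindered secondary hydroxyl without enolising the ketone.

Step 16
Reactants: 25 6α-silyloxy enone
Product: 26 (13E)-15-(tert-butyldiphenylsilyloxy)-6α-(triethylsilyloxy)labda-8,13-dien-7α-ol
Conditions: LiBH(s-Bu)3, THF, −78 °C; aq. NH4Cl at −78 °C
Reagents that add atoms: none
Why: The bulky borohydride should reduce the β,β-disubstituted enone in the 1,2 sense and deliver hydride along the equatorial trajectory from the β face, away from the 5α-H and the α-tilted 6α-silyloxy group, giving the pseudoaxial 7α-alcohol; the cold quench avoids silyl migration to the new alkoxide.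

Step 17
Reactants: 26 7α-alcohol
Product: 27 (13E)-15-(tert-butyldiphenylsilyloxy)-6α-(triethylsilyloxy)labda-8,13-dien-7α-yl 3-methylbutanoate
Conditions: 3-methylbutanoyl chloride, pyridine, DMAP (cat.), CH2Cl2, 0 °C → rt
Reagents that add atoms: 3-methylbutanoyl chloride, CC(C)CC(Cl)=O
Why: DMAP-catalysed acylation of the secondary allylic alcohol gives the ester with retention at C7.

Step 18
Reactants: 27 7α-ester
Product: 28 (13E)-15-(tert-butyldiphenylsilyloxy)-6α-hydroxylabda-8,13-dien-7α-yl 3-methylbutanoate
Conditions: pyridinium p-toluenesulfonate (cat.), MeOH–CH2Cl2, 0 °C → rt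
Reagents that add atoms: none
Why: Mild acid methanolysis should remove the secondary triethylsilyl ether while the far more acid-stable tert-butyldiphenylsilyl ether and the ester remain (selective desilylation).

Step 19
Reactants: 28 6α-alcohol
Product: 29 (13E)-15-(tert-butyldiphenylsilyloxy)-6-oxolabda-8,13-dien-7α-yl 3-methylbutanoate
Conditions: Dess–Martin periodinane, pyridine, CH2Cl2, 0 °C → rt
Reagents that add atoms: none
Why: Dess–Martin oxidation under buffered, near-neutral conditions converts the alcohol to the 6-ketone without enolisation toward C7 or C5.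

Step 20
Reactants: 29 6-ketone
Product: 30 (13E)-15-(tert-butyldiphenylsilyloxy)-6β-hydroxylabda-8,13-dien-7α-yl 3-methylbutanoate
Conditions: NaBH4, CeCl3·7H2O, MeOH, −40 °C
Reagents that add atoms: none
Why: Luche-type borohydride reduction should deliver hydride to C6 from the α face because the β face is closed by the syn-axial C4β and C10 methyls, giving the axial 6β-alcohol, which is trans-diaxial to the 7α-ester and so cannot take over its acyl group.

Step 21
Reactants: 30 6β-alcohol
Product: 31 (13E)-6β-acetoxy-15-(tert-butyldiphenylsilyloxy)labda-8,13-dien-7α-yl 3-methylbutanoate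
Conditions: Ac2O, DMAP, pyridine, 40 °C
Reagents that add atoms: acetic anhydride, CC(=O)OC(C)=O
Why: DMAP-catalysed acetylation with gentle warming should acylate the hindered axial 6β-hydroxyl, the only free hydroxyl in the molecule.

Step 22
Reactants: 31 diester silyl ether
Product: 32 (13E)-6β-acetoxy-15-hydroxylabda-8,13-dien-7α-yl 3-methylbutanoate
Conditions: HF·pyridine, pyridine, THF, 0 °C → rt
Reagents that add atoms: none
Why: Buffered fluoride cleaves the silicon–oxygen bond of the primary silyl ether under conditions that leave both esters in place (desilylation).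

Step 23
Reactants: 32 allylic alcohol
Product: 33 (13E)-6β-acetoxy-15-oxolabda-8,13-dien-7α-yl 3-methylbutanoate
Conditions: MnO2 (activated, excess), CH2Cl2, rt
Reagents that add atoms: none
Why: MnO2 oxidises the primary allylic alcohol selectively to the enal without E/Z isomerisation or over-oxidation.

Step 24
Reactants: 33 enal
Product: 34 (13E)-6β-acetoxy-7α-(3-methylbutanoyloxy)labda-8,13-dien-15-oic acid (target)
Conditions: NaClO2, NaH2PO4, 2-methyl-2-butene, t-BuOH–H2O, 0 °C → rt
Reagents that add atoms: sodium chlorite, [Na+].[O-]Cl=O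
Why: Pinnick (Lindgren) oxidation converts the enal to the acid under buffered conditions, with 2-methyl-2-butene scavenging hypochlorous acid so that the alkenes and both esters are untouched.

## Compound list

1 | 3-(trimethylsilyl)prop-2-yn-1-ol | C[Si](C)(C)C#CCO | starting material
2 | (Z)-3-(trimethylsilyl)prop-2-en-1-ol | C[Si](C)(C)/C=C\CO | intermediate
3 | (Z)-(3-bromoprop-1-en-1-yl)trimethylsilane | C[Si](C)(C)/C=C\CBr | intermediate
4 | (R)-carvone | CC1=CC[C@@H](C(C)=C)CC1=O | starting material
5 | lithium dienolate of carvone | CC1=CC[C@@H](C(C)=C)C=C1O[Li] | intermediate (not isolated)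
6 | 6-methylcarvone, (5R,6S) trans epimer shown, used as the C6 epimer mixture | CC1=CC[C@@H](C(C)=C)[C@H](C)C1=O | intermediate
7 | lithium enolate of 6-methylcarvone | CC1=CC[C@@H](C(C)=C)C(C)=C1O[Li] | intermediate (not isolated)
8 | (5S,6S)-2,6-dimethyl-5-(prop-1-en-2-yl)-6-[(2Z)-3-(trimethylsilyl)prop-2-en-1-yl]cyclohex-2-en-1-one | CC1=CC[C@@H](C(C)=C)[C@](C)(C/C=C\[Si](C)(C)C)C1=O | intermediate
9 | (4aS,8aS)-2,5,5,8a-tetramethyl-4a,5,8,8a-tetrahydronaphthalen-1(4H)-one | CC1=CC[C@H]2C(C)(C)C=CC[C@]2(C)C1=O | intermediate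
10 | (4aS,8aS)-2,5,5,8a-tetramethyl-4a,5,6,7,8,8a-hexahydronaphthalen-1(4H)-one | CC1=CC[C@H]2C(C)(C)CCC[C@]2(C)C1=O | intermediate
11 | but-3-yn-1-ol | C#CCCO | starting material
12 | (but-3-yn-1-yloxy)(tert-butyl)dimethylsilane | C#CCCO[Si](C)(C)C(C)(C)C | intermediate
13 | (E)-alkenyl(dimethyl)alane from 12 | C/C(CCO[Si](C)(C)C(C)(C)C)=C\[Al](C)C | intermediate (not isolated)
14 | lithium (E)-alkenyl(butyl)dimethylaluminate | [Li+].C/C(CCO[Si](C)(C)C(C)(C)C)=C\[Al-](C)(C)CCCC | intermediate (not isolated)
15 | (E)-5-(tert-butyldimethylsilyloxy)-3-methylpent-2-en-1-ol | C/C(CCO[Si](C)(C)C(C)(C)C)=C\CO | intermediate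
16 | (E)-1-(tert-butyldiphenylsilyloxy)-5-(tert-butyldimethylsilyloxy)-3-methylpent-2-ene | C/C(CCO[Si](C)(C)C(C)(C)C)=C\CO[Si](c1ccccc1)(c1ccccc1)C(C)(C)C | intermediate
17 | (E)-5-(tert-butyldiphenylsilyloxy)-3-methylpent-3-en-1-ol | C/C(CCO)=C\CO[Si](c1ccccc1)(c1ccccc1)C(C)(C)C | intermediate
18 | (E)-tert-butyl[(5-iodo-3-methylpent-2-en-1-yl)oxy]diphenylsilane | C/C(CCI)=C\CO[Si](c1ccccc1)(c1ccccc1)C(C)(C)C | intermediate
19 | (E)-5-(tert-butyldiphenylsilyloxy)-3-methylpent-3-en-1-yllithium | C/C(CC[Li])=C\CO[Si](c1ccccc1)(c1ccccc1)C(C)(C)C | intermediate (not isolated)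
20 | (E)-5-(tert-butyldiphenylsilyloxy)-3-methylpent-3-en-1-ylcerium dichloride | C/C(CC[Ce](Cl)Cl)=C\CO[Si](c1ccccc1)(c1ccccc1)C(C)(C)C | intermediate (not isolated)
21 | (13E)-15-(tert-butyldiphenylsilyloxy)-9-hydroxylabda-7,13-diene (9β-OH, side chain α) | CC1=CC[C@H]2C(C)(C)CCC[C@]2(C)[C@]1(O)CC/C(C)=C/CO[Si](c1ccccc1)(c1ccccc1)C(C)(C)C | intermediate
22 | (13E)-15-(tert-butyldiphenylsilyloxy)labda-8,13-dien-7-one | O=C1C[C@H]2C(C)(C)CCC[C@]2(C)C(CC/C(C)=C/CO[Si](c3ccccc3)(c3ccccc3)C(C)(C)C)=C1C | intermediate
23 | lithium 6,8-dien-7-olate of 22 | [Li]OC1=C[C@H]2C(C)(C)CCC[C@]2(C)C(CC/C(C)=C/CO[Si](c3ccccc3)(c3ccccc3)C(C)(C)C)=C1C | intermediate (not isolated)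
24 | (13E)-15-(tert-butyldiphenylsilyloxy)-6α-hydroxylabda-8,13-dien-7-one | O=C1[C@H](O)[C@H]2C(C)(C)CCC[C@]2(C)C(CC/C(C)=C/CO[Si](c3ccccc3)(c3ccccc3)C(C)(C)C)=C1C | intermediate
25 | (13E)-15-(tert-butyldiphenylsilyloxy)-6α-(triethylsilyloxy)labda-8,13-dien-7-one | O=C1[C@H](O[Si](CC)(CC)CC)[C@H]2C(C)(C)CCC[C@]2(C)C(CC/C(C)=C/CO[Si](c3ccccc3)(c3ccccc3)C(C)(C)C)=C1C | intermediate
26 | (13E)-15-(tert-butyldiphenylsilyloxy)-6α-(triethylsilyloxy)labda-8,13-dien-7α-ol | O[C@@H]1[C@H](O[Si](CC)(CC)CC)[C@H]2C(C)(C)CCC[C@]2(C)C(CC/C(C)=C/CO[Si](c3ccccc3)(c3ccccc3)C(C)(C)C)=C1C | intermediate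
27 | (13E)-15-(tert-butyldiphenylsilyloxy)-6α-(triethylsilyloxy)labda-8,13-dien-7α-yl 3-methylbutanoate | CC(C)CC(=O)O[C@@H]1[C@H](O[Si](CC)(CC)CC)[C@H]2C(C)(C)CCC[C@]2(C)C(CC/C(C)=C/CO[Si](c3ccccc3)(c3ccccc3)C(C)(C)C)=C1C | intermediate
28 | (13E)-15-(tert-butyldiphenylsilyloxy)-6α-hydroxylabda-8,13-dien-7α-yl 3-methylbutanoate | CC(C)CC(=O)O[C@@H]1[C@H](O)[C@H]2C(C)(C)CCC[C@]2(C)C(CC/C(C)=C/CO[Si](c3ccccc3)(c3ccccc3)C(C)(C)C)=C1C | intermediate
29 | (13E)-15-(tert-butyldiphenylsilyloxy)-6-oxolabda-8,13-dien-7α-yl 3-methylbutanoate | CC(C)CC(=O)O[C@@H]1C(=O)[C@H]2C(C)(C)CCC[C@]2(C)C(CC/C(C)=C/CO[Si](c3ccccc3)(c3ccccc3)C(C)(C)C)=C1C | intermediate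
30 | (13E)-15-(tert-butyldiphenylsilyloxy)-6β-hydroxylabda-8,13-dien-7α-yl 3-methylbutanoate | CC(C)CC(=O)O[C@@H]1[C@@H](O)[C@H]2C(C)(C)CCC[C@]2(C)C(CC/C(C)=C/CO[Si](c3ccccc3)(c3ccccc3)C(C)(C)C)=C1C | intermediate
31 | (13E)-6β-acetoxy-15-(tert-butyldiphenylsilyloxy)labda-8,13-dien-7α-yl 3-methylbutanoate | CC(C)CC(=O)O[C@@H]1[C@@H](OC(C)=O)[C@H]2C(C)(C)CCC[C@]2(C)C(CC/C(C)=C/CO[Si](c3ccccc3)(c3ccccc3)C(C)(C)C)=C1C | intermediate
32 | (13E)-6β-acetoxy-15-hydroxylabda-8,13-dien-7α-yl 3-methylbutanoate | CC(C)CC(=O)O[C@@H]1[C@@H](OC(C)=O)[C@H]2C(C)(C)CCC[C@]2(C)C(CC/C(C)=C/CO)=C1C | intermediate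
33 | (13E)-6β-acetoxy-15-oxolabda-8,13-dien-7α-yl 3-methylbutanoate | CC(C)CC(=O)O[C@@H]1[C@@H](OC(C)=O)[C@H]2C(C)(C)CCC[C@]2(C)C(CC/C(C)=C/C=O)=C1C | intermediate
34 | (13E)-6β-acetoxy-7α-(3-methylbutanoyloxy)labda-8,13-dien-15-oic acid (CNP0328312.2) | CC(C)CC(=O)O[C@@H]1[C@@H](OC(C)=O)[C@H]2C(C)(C)CCC[C@]2(C)C(CC/C(C)=C/C(=O)O)=C1C | target

## Step count and risks

Total step count: 24.
Longest linear sequence: 18 steps (steps 1, 2, 4, 5, 6 and 12–24 from compound 1; the branch from compound 11, steps 7–24, is equally long).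

Three steps most likely to fail:

Step 5 (key cyclisation). Protodesilylation of the vinylsilane, or capture and proton loss at the C4 cation, may outrun ring closure, and loss of the C5 proton from the cation would scramble the ring fusion. The fallback sets out from 8. The isopropenyl group is hydrated by Mukaiyama hydration (Co(acac)2 cat., PhSiH3, O2, i-PrOH, rt) to 5-(2-hydroxypropan-2-yl)-2,6-dimethyl-6-[(2Z)-3-(trimethylsilyl)prop-2-en-1-yl]cyclohex-2-en-1-one F1. The C4 cation is then made by ionisation instead of protonation (BF3·OEt2, CH2Cl2, −78 → −20 °C), so that no protic acid is present while the vinylsilane closes ring A. This comes back to the route at 9.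

Step 16 (C7 reduction). Facial selectivity may be poor or reversed, with hydride entering along the axial trajectory from the α face, or the hindered enone may react sluggishly. The fallback sets out from 25 and uses the opposite selectivity on purpose. NaBH4/CeCl3·7H2O (MeOH, −78 °C) is expected to give (13E)-15-(tert-butyldiphenylsilyloxy)-6α-(triethylsilyloxy)labda-8,13-dien-7β-ol F2 by axial attack. Mitsunobu esterification of F2 with 3-methylbutanoic acid (PPh3, diisopropyl azodicarboxylate, toluene, 0 °C → rt) then inverts C7 and installs the ester in one operation. This comes back to the route at 27.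

Step 14 (C6 hydroxylation). Removal of the axial 6β proton, which is screened by the C4β and C10 methyls, may be slow, allowing γ-deprotonation at C11 with oxidation at C8, or addition of the enolate to the sulfonimine by-product. The fallback sets out from 22 and avoids a strong base. α′-Acetoxylation with Mn(OAc)3·2H2O (trivalent manganese; benzene, reflux with removal of water) should give (13E)-6α-acetoxy-15-(tert-butyldiphenylsilyloxy)labda-8,13-dien-7-one F3 through the manganese enolate. Brief methanolysis (K2CO3, MeOH, 0 °C) frees the ketol. This comes back to the route at 24.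

## Further compounds

F1 | step 5 | 5-(2-hydroxypropan-2-yl)-2,6-dimethyl-6-[(2Z)-3-(trimethylsilyl)prop-2-en-1-yl]cyclohex-2-en-1-one (5R,6S) | CC1=CC[C@@H](C(C)(C)O)[C@](C)(C/C=C\[Si](C)(C)C)C1=O
F2 | step 16 | (13E)-15-(tert-butyldiphenylsilyloxy)-6α-(triethylsilyloxy)labda-8,13-dien-7β-ol | O[C@H]1[C@H](O[Si](CC)(CC)CC)[C@H]2C(C)(C)CCC[C@]2(C)C(CC/C(C)=C/CO[Si](c3ccccc3)(c3ccccc3)C(C)(C)C)=C1C
F3 | step 14 | (13E)-6α-acetoxy-15-(tert-butyldiphenylsilyloxy)labda-8,13-dien-7-one | O=C1[C@H](OC(C)=O)[C@H]2C(C)(C)CCC[C@]2(C)C(CC/C(C)=C/CO[Si](c3ccccc3)(c3ccccc3)C(C)(C)C)=C1C
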